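**Plan**
1. Daucane numbering: C1 (quaternary, C–Me), C2, C3, C4 (isopropyl carbinol) and C5 (fusion CH) form the five-membered ring; C5, C6 (anisoate), C7, C8=C9 and C10 (acetate) with C1 form the seven-membered ring. β is the face of the C1 methyl.
2. The retrosynthesis cuts the two ester C–O bonds and the C4–isopropyl bond. It then joins C6 to C10: the two oxygenated carbons are 1,4-related across the C1–C5 fusion bond, so the seven-membered ring is a ring-opened cyclobutane-1,2-diol.
3. The resulting 5-4-5 tricycle is cut at C1–C10 and C5–C6 into 3-methylcyclopent-2-enone and 4-methyl-1,2-bis(trimethylsilyloxy)cyclopentene, the latter from dimethyl 3-methylglutarate.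
4. Forward: the cyclopentanone ring is bought, the cyclobutane is closed by [2+2] photocycloaddition, and glycol cleavage of C6–C10 merges the four-membered and the second five-membered ring into the seven-membered ring. C8=C9, the isopropyl group and the two esters follow.
5. Stereochemistry: C1 (absolute) from a chiral Lewis acid in the photocycloaddition; C5 by equilibration to the trans-fused ketone; C10 by CBS reduction; C4 by addition anti to the angular methyl; C6 by hydroxyl-directed reduction from the C4 carbinol.

Key step: step 2

Remark: compounds 4–11 are carried as mixtures of C8 epimers that converge in step 7 (their SMILES leave C8 open). The C6 configuration of 9–19 is provisional and is set finally in step 14.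

**Step 1**
Reactants: 1 dimethyl 3-methylpentanedioate
Product: 2 4-methyl-1,2-bis(trimethylsilyloxy)cyclopent-1-ene
Conditions: Na, Me3SiCl, toluene, reflux
Reagents that add atoms: chlorotrimethylsilane, C[Si](C)(C)Cl
Why: Acyloin condensation in its Rühlmann form, in which sodium couples the two ester carbons to the five-membered enediolate and Me3SiCl traps it and the methoxide, which suppresses Dieckmann side reactions.

**Step 2**
Reactants: 3 3-methylcyclopent-2-en-1-one; 2 4-methyl-1,2-bis(trimethylsilyloxy)cyclopent-1-ene
Product: 4 cis-anti-cis 5-4-5 photoadduct (1S)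
Conditions: 2 (5 equiv), AlBr3-activated prolinol-derived B-aryl oxazaborolidine (50 mol %, the antipode that shields the Re face of C1), hν (366 nm), CH2Cl2, −75 °C
Reagents that add atoms: none
Why: Proposed new method: the closest known reactions are the uncatalysed triplet [2+2] photocycloaddition of cyclopentenones to 1,2-bis(silyloxy)cycloalkenes, which gives this cis-anti-cis skeleton as a racemate, and the enantioselective intermolecular enone–alkene photocycloaddition of cyclohex-2-enones under chiral AlBr3-activated oxazaborolidines, but the two have not been combined on a cyclopentenone with a bis(silyloxy)alkene. Coordination of the Lewis acid to the C4 carbonyl should shift the π,π* band to longer wavelength so that 366 nm light excites mainly the complex, whose triplet adds the electron-rich alkene to a 1,4-diradical that closes the cyclobutane by radical recombination after intersystem crossing, forming C5–C6 and C1–C10. C1 and C5 must be cis because a trans-fused bicyclo[3.2.0]heptanone is too strained, C6 and C10 are cis because both lie in the cyclopentene ring, and the anti arrangement of the two five-membered rings follows from steric repulsion in the diradical. The absolute configuration at C1 rests on reagent control alone, the catalyst aryl group covering the Re face of the β-carbon so that the alkene adds to its Si face, whereas regiochemistry needs no control because the alkene is symmetric about C6/C10. C8 is not controlled and need not be. A thermal Lewis-acid-promoted Michael–aldol [2+2] of the silyl enol ether, the most likely background path, would form the same two bonds.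

**Step 3**
Reactants: 4 cis-anti-cis 5-4-5 photoadduct
Product: 5 C4 ethylene ketal of the photoadduct
Conditions: Me3SiOCH2CH2OSiMe3, Me3SiOTf (5 mol %), CH2Cl2, −78 °C; pyridine
Reagents that add atoms: 1,2-bis(trimethylsilyloxy)ethane, C[Si](C)(C)OCCO[Si](C)(C)C
Why: Noyori ketalisation under aprotic conditions at −78 °C, which should keep the silyl ethers in place, so that no β-hydroxy ketone is exposed to retro-aldol cleavage and the donor–acceptor cyclobutane is not opened.

**Step 4**
Reactants: 5 C4 ethylene ketal of the photoadduct
Product: 8 trans-fused 4,4-ethylenedioxy-6,10-dione, via cyclobutane-1,2-diol 6 (not isolated), via cis-fused dione 7 (not isolated)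
Conditions: K2CO3, MeOH, rt; NaIO4, H2O, 0 °C; then K2CO3, MeOH, rt
Reagents that add atoms: none
Why: Methanolysis of the tertiary silyl ethers, periodate glycol cleavage of the strained cis-cyclobutane-1,2-diol to the cycloheptane-1,4-dione and, in the same carbonate medium, epimerisation of C5 next to the C6 ketone to the trans-fused hydroazulene, which should be the more stable isomer.

**Step 5**
Reactants: 8 trans-fused 4,4-ethylenedioxy-6,10-dione
Product: 9 6β-hydroxy-10-ketone
Conditions: L-Selectride (1.05 equiv), THF, −78 °C; H2O
Reagents that add atoms: none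
Why: Chemoselective hydride reduction in which the bulky borohydride reaches the C6 carbonyl far faster than the neopentyl C10 carbonyl, and equatorial attack, away from the 1,3-related angular methyl, should give the axial 6β-alcohol.

**Step 6**
Reactants: 9 6β-hydroxy-10-ketone
Product: 10 6β-silyl ether
Conditions: TBSOTf, 2,6-lutidine, CH2Cl2, −78 °C
Reagents that add atoms: tert-butyldimethylsilyl triflate, CC(C)(C)[Si](C)(C)OS(=O)(=O)C(F)(F)F
Why: Standard silylation of a hindered secondary alcohol, in which the secondary hydroxyl of the open hydroxy ketone should react faster than the tertiary hydroxyl of any transannular hemiketal, so that the equilibrium drains to 10.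

**Step 7**
Reactants: 10 6β-silyl ether
Product: 12 8-en-10-one, via trimethylsilyl enol ether 11 (not isolated)
Conditions: LDA, Me3SiCl, THF, −78 °C; then Pd(OAc)2 (10 mol %), O2, DMSO, rt
Reagents that add atoms: none
Why: Saegusa–Ito dehydrogenation, in which the C10 ketone can enolise only towards C9 because C1 is quaternary, and β-hydride elimination from the palladium enolate places the double bond at C8=C9 and removes the C8 stereocentre.

**Step 8**
Reactants: 12 8-en-10-one
Product: 13 10α-allylic alcohol
Conditions: (S)-Me-CBS oxazaborolidine (20 mol %), catecholborane, toluene, −78 °C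
Reagents that add atoms: none
Why: Corey–Bakshi–Shibata reduction in which, with the quaternary C1 flank as the large group, the (S)-catalyst should deliver hydride to the β-face of C10, syn to the angular methyl and against the intrinsic bias of the ketone, to give the 10α-alcohol.

**Step 9**
Reactants: 13 10α-allylic alcohol
Product: 14 C4 ketone
Conditions: PPTS, acetone/H2O, 45 °C
Reagents that add atoms: water, O
Why: Acid-catalysed ketal hydrolysis under pyridinium buffering, which should be mild enough to spare the secondary silyl ether and the allylic alcohol.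

**Step 10**
Reactants: 14 C4 ketone; 15 isopropylmagnesium chloride
Product: 16 4β,10α-diol
Conditions: 15 (3 equiv), anhydrous CeCl3, THF, −78 → 0 °C
Reagents that add atoms: none
Why: Organocerium 1,2-addition, in which the weakly basic reagent should add to the enolisable α-branched cyclopentanone without enolisation or β-elimination of the C6 silyloxy group, from the α-face anti to the 1,3-related angular methyl of the trans-fused bicycle, which sets the 4β-hydroxyl.

**Step 11**
Reactants: 16 4β,10α-diol; 17 acetic anhydride
Product: 18 10α-acetate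
Conditions: pyridine, DMAP (cat.), CH2Cl2, 0 °C → rt
Reagents that add atoms: none
Why: Chemoselective acylation of the secondary allylic hydroxyl, the hindered tertiary 4-hydroxyl being inert under these conditions.

**Step 12**
Reactants: 18 10α-acetate
Product: 19 4β,6β-diol 10-acetate
Conditions: HF·pyridine, pyridine, THF, 0 °C → rt
Reagents that add atoms: none
Why: Fluoride-mediated cleavage of the silyl ether under buffered conditions that should leave the allylic acetate and the tertiary alcohol intact.

**Step 13**
Reactants: 19 4β,6β-diol 10-acetate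
Product: 20 4β-hydroxy-6-ketone
Conditions: Dess–Martin periodinane, NaHCO3, CH2Cl2, 0 °C; crude product used at once
Reagents that add atoms: none
Why: Dess–Martin oxidation of the only secondary alcohol under non-basic conditions, chosen to avoid retro-aldol cleavage, conjugation of the β,γ-double bond and vinylogous loss of acetate.

**Step 14**
Reactants: 20 4β-hydroxy-6-ketone
Product: 21 4β,6α-diol 10-acetate
Conditions: Me4NBH(OAc)3, MeCN/AcOH, −30 °C
Reagents that add atoms: none
Why: Evans–Saksena hydroxyl-directed reduction, in which the 4β-hydroxyl binds boron and delivers hydride intramolecularly to the β-face of the C6 carbonyl, which sets the 6α-alcohol (1,3-anti diol) and leaves the acetate alone.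

**Step 15**
Reactants: 21 4β,6α-diol 10-acetate; 22 4-methoxybenzoyl chloride
Product: 23 target
Conditions: Et3N, DMAP, CH2Cl2, rt
Reagents that add atoms: none
Why: DMAP-catalysed acyl transfer to the secondary 6α-hydroxyl, the tertiary 4-hydroxyl being too hindered to compete.

**Compound list**
1 | dimethyl 3-methylpentanedioate | COC(=O)CC(C)CC(=O)OC | starting material
2 | 4-methyl-1,2-bis(trimethylsilyloxy)cyclopent-1-ene | CC1CC(O[Si](C)(C)C)=C(O[Si](C)(C)C)C1 | intermediate
3 | 3-methylcyclopent-2-en-1-one | CC1=CC(=O)CC1 | starting material
4 | cis-anti-cis photoadduct, (1S)-6,10-bis(trimethylsilyloxy)-6,10-cyclo-11,12,13-trinordaucan-4-one (cyclobutane C1–C5–C6–C10; 1-Me and H-5 on one face, both OSiMe3 on the other; C8 epimers) | C[C@]12CCC(=O)[C@H]1[C@]3(O[Si](C)(C)C)CC(C)C[C@]23O[Si](C)(C)C | intermediate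
5 | 4,4-ethylenedioxy ketal of 4 (C8 epimers) | C[C@]12CCC3(OCCO3)[C@H]1[C@]4(O[Si](C)(C)C)CC(C)C[C@]24O[Si](C)(C)C | intermediate
6 | 4,4-ethylenedioxy-6,10-cyclo-11,12,13-trinordaucane-6,10-diol (cis-diol, C8 epimers) | C[C@]12CCC3(OCCO3)[C@H]1[C@]4(O)CC(C)C[C@]24O | intermediate
7 | cis-fused 4,4-ethylenedioxy-11,12,13-trinordaucane-6,10-dione (1β-Me, 5β-H; C8 epimers) | O=C1CC(C)CC(=O)[C@@]2(C)CCC3(OCCO3)[C@@H]12 | intermediate
8 | trans-fused 4,4-ethylenedioxy-11,12,13-trinordaucane-6,10-dione (1β-Me, 5α-H; C8 epimers) | O=C1CC(C)CC(=O)[C@@]2(C)CCC3(OCCO3)[C@H]12 | intermediate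
9 | 4,4-ethylenedioxy-6β-hydroxy-11,12,13-trinordaucan-10-one (5α-H; C8 epimers) | O[C@@H]1CC(C)CC(=O)[C@@]2(C)CCC3(OCCO3)[C@H]12 | intermediate
10 | 6β-(tert-butyldimethylsilyloxy)-4,4-ethylenedioxy-11,12,13-trinordaucan-10-one (C8 epimers) | CC(C)(C)[Si](C)(C)O[C@@H]1CC(C)CC(=O)[C@@]2(C)CCC3(OCCO3)[C@H]12 | intermediate
11 | 6β-(tert-butyldimethylsilyloxy)-4,4-ethylenedioxy-10-(trimethylsilyloxy)-11,12,13-trinordauc-9-ene (C8 epimers) | CC(C)(C)[Si](C)(C)O[C@@H]1CC(C)C=C(O[Si](C)(C)C)[C@@]2(C)CCC3(OCCO3)[C@H]12 | intermediate
12 | 6β-(tert-butyldimethylsilyloxy)-4,4-ethylenedioxy-11,12,13-trinordauc-8-en-10-one | CC(C)(C)[Si](C)(C)O[C@@H]1CC(C)=CC(=O)[C@@]2(C)CCC3(OCCO3)[C@H]12 | intermediate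
13 | 6β-(tert-butyldimethylsilyloxy)-4,4-ethylenedioxy-11,12,13-trinordauc-8-en-10α-ol | CC(C)(C)[Si](C)(C)O[C@@H]1CC(C)=C[C@@H](O)[C@@]2(C)CCC3(OCCO3)[C@H]12 | intermediate
14 | 6β-(tert-butyldimethylsilyloxy)-10α-hydroxy-11,12,13-trinordauc-8-en-4-one (5α-H) | CC(C)(C)[Si](C)(C)O[C@@H]1CC(C)=C[C@@H](O)[C@@]2(C)CCC(=O)[C@H]12 | intermediate
15 | isopropylmagnesium chloride | CC(C)[Mg]Cl | starting material
16 | 6β-(tert-butyldimethylsilyloxy)dauc-8-ene-4β,10α-diol | CC(C)(C)[Si](C)(C)O[C@@H]1CC(C)=C[C@@H](O)[C@@]2(C)CC[C@@](O)(C(C)C)[C@H]12 | intermediate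
17 | acetic anhydride | CC(=O)OC(C)=O | starting material
18 | 10α-acetoxy-6β-(tert-butyldimethylsilyloxy)dauc-8-en-4β-ol | CC(C)(C)[Si](C)(C)O[C@@H]1CC(C)=C[C@@H](OC(C)=O)[C@@]2(C)CC[C@@](O)(C(C)C)[C@H]12 | intermediate
19 | 10α-acetoxydauc-8-ene-4β,6β-diol | O[C@@H]1CC(C)=C[C@@H](OC(C)=O)[C@@]2(C)CC[C@@](O)(C(C)C)[C@H]12 | intermediate
20 | 10α-acetoxy-4β-hydroxydauc-8-en-6-one (5α-H) | O=C1CC(C)=C[C@@H](OC(C)=O)[C@@]2(C)CC[C@@](O)(C(C)C)[C@H]12 | intermediate
21 | 10α-acetoxydauc-8-ene-4β,6α-diol | O[C@H]1CC(C)=C[C@@H](OC(C)=O)[C@@]2(C)CC[C@@](O)(C(C)C)[C@H]12 | intermediate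
22 | 4-methoxybenzoyl chloride | COc1ccc(cc1)C(Cl)=O | starting material
23 | (1S,4R,5S,6S,10R)-10-acetoxy-4-hydroxydauc-8-en-6-yl 4-methoxybenzoate (6α-anisoate, 10α-acetate, 4β-OH, 5α-H, 1β-Me) | COc1ccc(C(=O)O[C@H]2CC(C)=C[C@@H](OC(C)=O)[C@@]3(C)CC[C@@](O)(C(C)C)[C@H]23)cc1 | target

**Step count and risks**
Total steps: 15. Longest linear sequence: 15 (from 1; compound 3 enters in step 2).

Most likely to fail, first: step 2. The Lewis acid may consume or desilylate the enediol ether in the dark, or open the donor–acceptor cyclobutane once formed, and excitation of uncomplexed enone may erode the face selection. The fallback sets out from 2 and 3. Irradiation without any additive (λ > 300 nm, CH2Cl2, −20 °C), the established uncatalysed reaction, would give the racemate, that is 4 together with the enantiomeric photoadduct F1. Ketalisation under the conditions of step 3 would give 5 together with the enantiomeric ketal F2. Preparative chromatography on a chiral stationary phase, each C8 epimer pair being sorted by core configuration, would then deliver 5, where the route is rejoined. In either case, antipodal material that survives to step 8 would be reduced by the (S)-catalyst mainly to the 10β-diastereomer and could be removed there.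

Second: step 8. The preference of the C10 carbonyl for hydride attack anti to the angular methyl may override the catalyst and give poor facial selectivity. The fallback sets out from 12 and uses that preference. Luche reduction (NaBH4, CeCl3·7H2O, MeOH, −78 °C) should give the 10β-allylic alcohol F3. Mitsunobu inversion with 4-nitrobenzoic acid (PPh3, DIAD, toluene, 0 °C → rt), with the nucleophile entering from the open α-face, would give the 10α-4-nitrobenzoate F4. Methanolysis (K2CO3, MeOH) returns the route to 13.

Third: step 10. The secondary organometallic may enolise the ketone, with β-elimination of the C6 silyloxy group, or transfer a β-hydride instead of adding. The fallback sets out from 14. 2-Propenylmagnesium bromide with CeCl3, an sp2 nucleophile that is smaller and has no transferable β-hydride, would give the isopropenyl carbinol F5. Hydrogenation with Wilkinson's catalyst, selective for the 1,1-disubstituted over the trisubstituted double bond, returns the route to 16.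

Further compounds
F1 | step 2 | enantiomer of photoadduct 4 | C[C@@]12CCC(=O)[C@@H]1[C@@]3(O[Si](C)(C)C)CC(C)C[C@@]23O[Si](C)(C)C
F2 | step 2 | enantiomer of ketal 5 | C[C@@]12CCC3(OCCO3)[C@@H]1[C@@]4(O[Si](C)(C)C)CC(C)C[C@@]24O[Si](C)(C)C
F3 | step 8 | 6β-(tert-butyldimethylsilyloxy)-4,4-ethylenedioxy-11,12,13-trinordauc-8-en-10β-ol | CC(C)(C)[Si](C)(C)O[C@@H]1CC(C)=C[C@H](O)[C@@]2(C)CCC3(OCCO3)[C@H]12
F4 | step 8 | 6β-(tert-butyldimethylsilyloxy)-4,4-ethylenedioxy-11,12,13-trinordauc-8-en-10α-yl 4-nitrobenzoate | CC(C)(C)[Si](C)(C)O[C@@H]1CC(C)=C[C@@H](OC(=O)c4ccc(cc4)[N+](=O)[O-])[C@@]2(C)CCC3(OCCO3)[C@H]12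
F5 | step 10 | 6β-(tert-butyldimethylsilyloxy)-4α-(prop-1-en-2-yl)-11,12,13-trinordauc-8-ene-4β,10α-diol | CC(C)(C)[Si](C)(C)O[C@@H]1CC(C)=C[C@@H](O)[C@@]2(C)CC[C@@](O)(C(C)=C)[C@H]12
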